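Its constants stand for no real mixture; the result is computed.

What does this flask hold at the end of the run, given that two substrates compete for one coupling partner while the starting material also drains into a dormant form?

    starting material + free catalyst ⇌ catalyst intermediate A (K1 = 220 M⁻¹, k1 = 240 M⁻¹ s⁻¹)
    coupling partner + catalyst intermediate A → free catalyst + target (k2 = 42.2 M⁻¹ s⁻¹)
    second substrate + free catalyst ⇌ catalyst intermediate B (K3 = 200 M⁻¹, k3 = 127 M⁻¹ s⁻¹)
    coupling partner + catalyst intermediate B → free catalyst + second product (k4 = 19.2 M⁻¹ s⁻¹)
    target → over-reaction product (k5 = 0.00460 s⁻¹)
    starting material ⇌ dormant form (K6 = 6.68, k6 = 0.00224 s⁻¹)

starting material 13 mM; second substrate 13.0 mM; coupling partner 15.6 mM; free catalyst 0.11 mM; time 15 h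

* the state of affairs at 15 h: stopped, and by what, or still going (no working catalyst is left / it is still moving / the coupling partner has run out first / all of the starting material has reacted)
* part of the starting material gone at 15 h
* the over-reaction product standing at 15 h, as a percentage of the starting material charged

- what has gone from starting material into another species counts as reacted, even if it can come back
- the reaction counts as stopped when no species that holds the starting material changes by six tenths of a point or more over the second half of the time
- run time (flask): 15 h

The reckoning carries one quantity, the **selectivity exponent** σ, the selectivity factor of the two catalyst cycles: the coupling constant of intermediate A times the binding constant of starting material, divided by the same product for intermediate B.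

σ = 2.42

My reckoning runs in slow motion. In the first instants the catalyst binds, leaving about 15.5 % of it free. Catalyst intermediate A releases its substrate at 1.09 s⁻¹, faster than it couples at 0.658 s⁻¹, so the binding equilibria hold roughly. Dividing the two coupling rates then gives d ln y / d ln x = σ, where y is the fraction of the starting material not yet coupled and x the fraction of the second substrate left. Integrated, this is y = x^σ.

In the middle, the partner's initial half-life is 0.0663 h, close to the dormant relaxation half-life 0.0748 h. Dormancy therefore sets in during the coupling. Once equilibrated, a share 13.0 % of the pool stays free, and the exponent falls to 0.315. The two exponents bracket the flask, with x found by trial so that the substrates consumed equal the partner charged, 15.6 mM: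

σ early throughout: x = 0.556, y = 0.241, consumed 15.6 mM

dormant throughout: x = 0.200, y = 0.603, consumed 15.6 mM

At the end the partner, the limiting reagent, should give out first, since its charge is less than the two substrates together. Target has a half-life of 2.5 min, far shorter than the run, so target made becomes over-reaction product. My reckoning thus gives 39.7 % to 75.9 % over-reaction product and conversion of 92.2 % to 96.9 %, a range and not a single figure.

The forecast commits to single values: the coupling partner has run out first, conversion 93.9 %, over-reaction product 53 %. Its grounds include that “the target, with a lifetime of only a few minutes, has by then all become over-reaction product”.

The simulation gives the coupling partner has run out first, with 0 % of the partner left, conversion 94.0 % and over-reaction product 54.0 %. The forecast stands on all three.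

The end state of this flask reads as an exponent of 0.712, above 0.315 and below σ. The main reason over-reaction product stops at 54.0 % is the second substrate's binding to free catalyst: without that step it reaches >99.9 %. The simulated over-reaction product has moved by 5 points with the partner charged at 13.9 mM or 17.4 mM, all other amounts and the time held.

For the neighbouring flask with 22 mM of second substrate, the same budget gives these limits:

σ: x = 0.667, y = 0.375, consumed 15.5 mM

dormant: x = 0.429, y = 0.766, consumed 15.6 mM

That brackets over-reaction product between 23.4 % and 62.5 %. The neighbouring flask gives 42.1 %.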